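With 1000 substrate molecules charged per free catalyst, 500 turnovers of every catalyst give half of the charge as product. So before you spend material, decide which temperature plan can pay for that many turnovers.

| setting | west | east | Friday's | Saturday's | Sunday's |
|---|---|---|---|---|---|
| left-handed substrate | 0.034 M | 0.075 M | 0.050 M | 0.050 M | 0.050 M |
| right-handed substrate | 0.034 M | 0.075 M | 0.050 M | 0.050 M | 0.050 M |
| gas | 6.7 mM (held) | 6.7 mM (held) | 6.7 mM (held) | 6.7 mM (held) | 6.7 mM (held) |
| free catalyst | 0.10 mM | 0.10 mM | 0.10 mM | 0.10 mM | 0.10 mM |
| racemization catalyst | 7.5 mM | 7.5 mM | 7.5 mM | 7.5 mM | 7.5 mM |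
| temperature | 88 °C | 104 °C | 110 °C | 80 °C |  |
| remark | run made earlier | run made earlier |  |  | at 80 °C until 50 s, from then on at 110 °C |
| time |  |  | 4.0 min | 4.0 min | 4.0 min |

| run | time / min | left-handed product / % |
|---|---|---|
| west | 0.500 | 11.3 |
| west | 1.33 | 27.1 |
| west | 2.50 | 40.0 |
| west | 4.00 | 49.4 |
| west | 6.00 | 55.0 |
| west | 8.00 | 57.4 |
| east | 0.500 | 8.4 |
| east | 1.00 | 17.0 |
| east | 1.33 | 21.7 |
| east | 2.00 | 29.7 |
| east | 2.50 | 34.7 |
| east | 3.00 | 37.7 |

(scatter of a reading: 0.5 percentage points)

1. which flask leads in amount of left-handed product, in percent of the left-handed substrate and right-handed substrate together charged ("all alike" within 1.5 percentage points) (Friday's / Saturday's / Sunday's / all alike)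
2. how much left-handed product is there at the end, in percent of the left-handed substrate and right-handed substrate together charged: Friday's
3. how much left-handed product is there at the end, in percent of the left-handed substrate and right-handed substrate together charged: Saturday's
4. how much left-handed product is there at the end, in percent of the left-handed substrate and right-handed substrate together charged: Sunday's

- free catalyst is single-handed; left-handed substrate and right-handed substrate are mirror images of each other, charged as a racemate, each of them at the stated concentration
- at the start none of the gas is in solution

Count the runs in turnovers, meaning left-handed product made per catalyst charged. In the west run the rate falls from 75.0 min⁻¹ to 42.6 min⁻¹ over its middle readings, which is a loss of 0.427 min⁻¹ for each turnover made. In the east run it falls from 190 min⁻¹ to 120 min⁻¹, a loss of 0.454 min⁻¹.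

I take these falls as straight lines, so the rate reaches zero at 404 turnovers in the west run and 770 in the east run. I also assume this total grows in step with c(left-handed substrate). At 0.050 M that makes 594 at 88 °C and 513 at 104 °C, so the hotter run reads lower, though these are readings that carry their scatter.

Continuing the line, my estimate of Saturday's turnover budget (its turnover number), the turnovers to left-handed product that one catalyst gives in all in that flask, is 634, and Friday's is 483.

If each flask closes on its budget exponentially at the figures above, my reckoning gives Saturday's 51.9 % and Friday's 40.4 %. Sunday's spends 29.9 % of the cold budget before the change and then earns on Friday's budget, which gives 44.8 %. So I would run cold.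

The forecast differs. It says “I assume a ceiling near 60% for all three flasks”, and it gives Friday's 52 %, Saturday's 35 % and Sunday's 50 %, with Friday's leading.

The flasks give Saturday's 48.0 %, Sunday's 44.0 % and Friday's 39.4 %, so Saturday's leads.

    reagent + free catalyst + left-handed substrate → free catalyst + left-handed product (k = 29000 M⁻² s⁻¹, Ea = 8.00 kJ mol⁻¹)
    reagent + free catalyst + right-handed substrate → free catalyst + right-handed product (k = 1400 M⁻² s⁻¹, Ea = 38.0 kJ mol⁻¹)
    left-handed substrate + racemization catalyst ⇌ right-handed substrate + racemization catalyst, rate k3*[racemization catalyst]*[left-handed substrate] forward; the back reaction follows from the equilibrium constant (k = 3.50 M⁻¹ s⁻¹, Ea = 71.0 kJ mol⁻¹)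
    reagent + free catalyst → spent catalyst (k = 2.60 M⁻¹ s⁻¹, Ea = 42.0 kJ mol⁻¹)
    gas ⇌ reagent, rate k5*(csat - [reagent]) (kL = 0.130 s⁻¹)
    (constants at 110 °C)

At the end Saturday's still holds 36.8 % of its free catalyst, and Friday's holds 4.00 %. Saturday's budget of 634 turnovers, applied to a neighbour flask that is Saturday's with 6.0 × 10⁻⁵ M of free catalyst, comes to 38.0 % of the charge. That neighbour flask holds 36.7 % left-handed product after 4.00 min, with 34.0 % of its free catalyst still free.

The data were computed from invented constants; noise was put on by code.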